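**Plan**

1. Unit A is the flavanone with the catechol ring (O1, C2, C3, C4, ring A); unit B is the 8-linked flavanone (atoms marked ″). Retrosynthetic cuts, in order: seven O–benzyl bonds; C3–H of unit A (from a C3–OH ketol); the C2–C3 bond of ring C of unit A (C2 returned to the neighbouring carbinol carbon, giving a 3-aroyl-3-hydroxy-2,3-dihydrobenzofuran); C2″–aryl of unit B; then the ketol C–O bonds, C3a–C3 of the benzofuran, C(sp)–C8″ and C2–O1.
2. Forward order: chromone ring of unit B; aryl propargyl ether; Sonogashira union; 5-exo-dig closure to the dihydrobenzofuran; oxidation to the tertiary α-ketol; one-carbon enlargement to ring C of unit A; conjugate arylation to complete unit B; deoxygenation; debenzylation.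
3. Enabling feature: C3 of unit A lies between the ring-A-conjugated C4 carbonyl and the O1-bearing C2. It can therefore start as an exocyclic aroyl carbon on a benzofuran-3-ol. The shift of C2 to that carbon brings it into the ring, so the hindered C3–C8″ bond is first made as an aryl–alkyne bond.
4. Stereochemistry: C2 of unit A comes from a copper-catalysed asymmetric propargylic etherification and migrates with retention. C3 is set by thermodynamic trans equilibration after the ketol hydroxyl is removed. C2″ comes from a catalyst-controlled palladium conjugate addition.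

Key step: step 11

Remark: compounds 1, 5, 8 and 17 are taken as purchasable; in steps 6 and 12 the ligand antipode is used if the sense of induction is opposite to that stated.

**Route**

Step 1
Reactants: 1 1-[2,4-bis(benzyloxy)-6-hydroxyphenyl]ethan-1-one
Product: 2 1-[4,6-bis(benzyloxy)-2-hydroxy-3-iodophenyl]ethan-1-one
Conditions: BnMe3N+ ICl2− (1.05 equiv), NaHCO3, CH2Cl2–MeOH, 25 °C
Reagents that add atoms: benzyltrimethylammonium dichloroiodate, C[N+](C)(C)Cc1ccccc1.Cl[I-]Cl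
Why: Electrophilic aromatic iodination of a chelated phenol, which should go to the ortho position C3 (between OH and one benzyloxy group) in preference to C5 between two benzyloxy groups.

Step 2
Reactants: 2 1-[4,6-bis(benzyloxy)-2-hydroxy-3-iodophenyl]ethan-1-one
Product: 4 5,7-bis(benzyloxy)-8-iodo-4H-chromen-4-one, via enaminone 3 (not isolated)
Conditions: Me2NCH(OMe)2, toluene, 100 °C; then HCl (aq), CH2Cl2, 25 °C
Reagents that add atoms: N,N-dimethylformamide dimethyl acetal, COC(OC)N(C)C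
Why: Enaminone formation at the methyl ketone followed by acid-promoted cyclisation of the free ortho phenol with loss of dimethylamine (standard chromone synthesis), which places the iodine at C8.

Step 3
Reactants: 5 3,4-bis(benzyloxy)benzaldehyde
Product: 6 rac-1-[3,4-bis(benzyloxy)phenyl]prop-2-yn-1-ol
Conditions: HC≡CMgBr, THF, 0 °C; then H2O
Reagents that add atoms: ethynylmagnesium bromide, C#C[Mg]Br
Why: 1,2-Addition of an alkynyl Grignard reagent to an aryl aldehyde.

Step 4
Reactants: 6 rac-1-[3,4-bis(benzyloxy)phenyl]prop-2-yn-1-ol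
Product: 7 rac-1-[3,4-bis(benzyloxy)phenyl]prop-2-yn-1-yl acetate
Conditions: Ac2O, Et3N, DMAP (cat.), CH2Cl2, 0 °C
Reagents that add atoms: acetic anhydride, CC(=O)OC(C)=O
Why: DMAP-catalysed acylation installs the leaving group needed for propargylic substitution.

Step 5
Reactants: 8 3,5-bis(benzyloxy)phenol
Product: 9 2-bromo-3,5-bis(benzyloxy)phenol
Conditions: NBS (1.0 equiv), i-Pr2NH (10 mol %), CH2Cl2, −78 °C
Reagents that add atoms: N-bromosuccinimide, O=C1CCC(=O)N1Br
Why: Amine-catalysed ortho-selective bromination of a phenol, in which the hydrogen-bonded N-bromoamine delivers bromine next to the OH while C4 is shielded by two benzyloxy groups.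

Step 6
Reactants: 7 rac-1-[3,4-bis(benzyloxy)phenyl]prop-2-yn-1-yl acetate; 9 2-bromo-3,5-bis(benzyloxy)phenol
Product: 10 (1R)-1-[3,4-bis(benzyloxy)phenyl]prop-2-yn-1-yl 2-bromo-3,5-bis(benzyloxy)phenyl ether
Conditions: Cu(MeCN)4PF6 (5 mol %), (S,S)-Ph-pybox (6 mol %), i-Pr2NEt, CH2Cl2, −20 °C
Reagents that add atoms: none
Why: Copper-catalysed enantioselective propargylic etherification, in which the racemic acetate converges on a planar copper allenylidene and the phenoxide attacks its γ-carbon on the face set by the chiral pybox ligand, fixing the future C2 of unit A.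

Step 7
Reactants: 10 (1R)-1-[3,4-bis(benzyloxy)phenyl]prop-2-yn-1-yl 2-bromo-3,5-bis(benzyloxy)phenyl ether; 4 5,7-bis(benzyloxy)-8-iodo-4H-chromen-4-one
Product: 11 5,7-bis(benzyloxy)-8-{(3S)-3-[3,4-bis(benzyloxy)phenyl]-3-[2-bromo-3,5-bis(benzyloxy)phenoxy]prop-1-yn-1-yl}-4H-chromen-4-one
Conditions: Pd(PPh3)2Cl2 (3 mol %), CuI (5 mol %), Et3N, THF, 25–40 °C
Reagents that add atoms: none
Why: Sonogashira coupling, in which the aryl iodide should react in preference to the hindered electron-rich aryl bromide and the stereocentre is untouched (the descriptor changes only because the priorities change).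

Step 8
Reactants: 11 5,7-bis(benzyloxy)-8-{(3S)-3-[3,4-bis(benzyloxy)phenyl]-3-[2-bromo-3,5-bis(benzyloxy)phenoxy]prop-1-yn-1-yl}-4H-chromen-4-one
Product: 12 5,7-bis(benzyloxy)-8-{(Z)-[(2S)-2-[3,4-bis(benzyloxy)phenyl]-4,6-bis(benzyloxy)-1-benzofuran-3(2H)-ylidene]methyl}-4H-chromen-4-one
Conditions: Pd(OAc)2 (5 mol %), XPhos (10 mol %), HCO2Na, DMF, 80 °C
Reagents that add atoms: none
Why: Reductive Heck cyclisation, in which oxidative addition into the Ar–Br bond and 5-exo-dig syn-carbopalladation close the dihydrobenzofuran and formate reduces the vinylpalladium, so the syn addition gives the Z alkene and C2 is not involved.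

Step 9
Reactants: 12 5,7-bis(benzyloxy)-8-{(Z)-[(2S)-2-[3,4-bis(benzyloxy)phenyl]-4,6-bis(benzyloxy)-1-benzofuran-3(2H)-ylidene]methyl}-4H-chromen-4-one
Product: 13 5,7-bis(benzyloxy)-8-{(S)-[(2S,3S)-2-[3,4-bis(benzyloxy)phenyl]-4,6-bis(benzyloxy)-3-hydroxy-2,3-dihydro-1-benzofuran-3-yl](hydroxy)methyl}-4H-chromen-4-one
Conditions: OsO4 (10 mol %), NMO, acetone–H2O, 25 °C
Reagents that add atoms: N-methylmorpholine N-oxide, C[N+]1([O-])CCOCC1; water, O
Why: Upjohn syn-dihydroxylation of the electron-rich exocyclic alkene, expected from the face anti to the C2 aryl group (both new centres are consumed in steps 10, 11 and 13, so their configuration does not matter).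

Step 10
Reactants: 13 5,7-bis(benzyloxy)-8-{(S)-[(2S,3S)-2-[3,4-bis(benzyloxy)phenyl]-4,6-bis(benzyloxy)-3-hydroxy-2,3-dihydro-1-benzofuran-3-yl](hydroxy)methyl}-4H-chromen-4-one
Product: 14 5,7-bis(benzyloxy)-8-{[(2S,3R)-2-[3,4-bis(benzyloxy)phenyl]-4,6-bis(benzyloxy)-3-hydroxy-2,3-dihydro-1-benzofuran-3-yl]carbonyl}-4H-chromen-4-one
Conditions: IBX, DMSO, 25 °C
Reagents that add atoms: none
Why: IBX oxidation of the secondary benzylic alcohol, which converts a 1,2-diol into the α-hydroxy ketone without cleaving the glycol C–C bond.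

Step 11
Reactants: 14 5,7-bis(benzyloxy)-8-{[(2S,3R)-2-[3,4-bis(benzyloxy)phenyl]-4,6-bis(benzyloxy)-3-hydroxy-2,3-dihydro-1-benzofuran-3-yl]carbonyl}-4H-chromen-4-one
Product: 16 5,7-bis(benzyloxy)-8-{(2S,3S)-2-[3,4-bis(benzyloxy)phenyl]-5,7-bis(benzyloxy)-3-hydroxy-4-oxo-3,4-dihydro-2H-chromen-3-yl}-4H-chromen-4-one, via potassium alkoxide 15 (not isolated)
Conditions: KN(SiMe3)2 (1.05 equiv), THF, −78 to 25 °C; then AcOH
Reagents that add atoms: none
Why: Deprotonation gives potassium alkoxide 15, in which the C3 oxide and the exocyclic aroyl C=O are chelated syn; the ring bond C2–C3 then shifts to the neighbouring carbonyl carbon while the former carbinol carbon becomes the ring-A-conjugated C4 ketone (anionic α-ketol, or acyloin, rearrangement). The closest known reaction type is the base-mediated ring expansion of 1-acylcycloalkanols to 2-hydroxycycloalkanones, for example 1-benzoylcyclopentanol to 2-hydroxy-2-phenylcyclohexanone and the D-homoannulation of 17-hydroxy-20-oxo steroids. The pyranone ring is not closed by a cyclisation: the five-membered O1–C2–C3–C3a–C7a ring is enlarged by one carbon through a suprafacial 1,2-carbon shift over a three-centre transition state, which inserts the former exocyclic carbonyl carbon (carrying C8″) between C2 and the new C4. C2 migrates with retention, so the configuration from step 6 is carried over; the new C3 carbinol centre is fixed by the chelated transition state (C3 aryl cis to the C2 aryl expected) and is removed in step 13, so either epimer serves. The step needs C2 to migrate and not the ring-A aryl carbon: under anionic conditions the carbanion-stabilising α-aryloxybenzyl carbon should be the better migrating group than the electron-rich trioxygenated aryl, and the product ketone, coplanar with ring A and stabilised as a vinylogous ester by O1 and the 7-oxygen, should be the thermodynamic sink of the reversible ketol manifold. Neither 14 nor 16 has an enolisable hydrogen or an aligned β-leaving group, so the base has no other outlet.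

Step 12
Reactants: 16 5,7-bis(benzyloxy)-8-{(2S,3S)-2-[3,4-bis(benzyloxy)phenyl]-5,7-bis(benzyloxy)-3-hydroxy-4-oxo-3,4-dihydro-2H-chromen-3-yl}-4H-chromen-4-one; 17 [4-(benzyloxy)phenyl]boronic acid
Product: 18 (2R)-5,7-bis(benzyloxy)-2-[4-(benzyloxy)phenyl]-8-{(2S,3S)-2-[3,4-bis(benzyloxy)phenyl]-5,7-bis(benzyloxy)-3-hydroxy-4-oxo-3,4-dihydro-2H-chromen-3-yl}-2,3-dihydro-4H-chromen-4-one
Conditions: Pd(OCOCF3)2 (5 mol %), (S)-t-BuPyOx (6 mol %), NH4PF6 (30 mol %), H2O (5 equiv), ClCH2CH2Cl, 60 °C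
Reagents that add atoms: none
Why: Palladium-catalysed asymmetric conjugate addition of an arylboronic acid to a chromone, in which the arylpalladium adds to C2″ on the face set by the pyridine-oxazoline ligand and the palladium enolate is protonated, while unit A has no enolisable hydrogen at this stage.

Step 13
Reactants: 18 (2R)-5,7-bis(benzyloxy)-2-[4-(benzyloxy)phenyl]-8-{(2S,3S)-2-[3,4-bis(benzyloxy)phenyl]-5,7-bis(benzyloxy)-3-hydroxy-4-oxo-3,4-dihydro-2H-chromen-3-yl}-2,3-dihydro-4H-chromen-4-one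
Product: 20 (2R,3S)-2-[3,4-bis(benzyloxy)phenyl]-5,7-bis(benzyloxy)-3-{(2R)-5,7-bis(benzyloxy)-2-[4-(benzyloxy)phenyl]-4-oxo-3,4-dihydro-2H-chromen-8-yl}-2,3-dihydro-4H-chromen-4-one, via samarium enolate 19 (not isolated)
Conditions: SmI2 (2.5 equiv), THF–MeOH, −78 °C; then TsOH·H2O (cat.), CH2Cl2, 25 °C
Reagents that add atoms: none
Why: SmI2 deoxygenation of an α-hydroxy ketone (ketyl, loss of hydroxide, enolate 19, protonation by MeOH at −78 °C before O1 can be eliminated), after which acid-catalysed enolisation should equilibrate C3 so that its aryl group lies trans to the fixed C2 aryl group (3S).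

Step 14
Reactants: 20 (2R,3S)-2-[3,4-bis(benzyloxy)phenyl]-5,7-bis(benzyloxy)-3-{(2R)-5,7-bis(benzyloxy)-2-[4-(benzyloxy)phenyl]-4-oxo-3,4-dihydro-2H-chromen-8-yl}-2,3-dihydro-4H-chromen-4-one
Product: 21 (2R,3S)-2-(3,4-dihydroxyphenyl)-5,7-dihydroxy-3-[(2R)-5,7-dihydroxy-2-(4-hydroxyphenyl)-4-oxo-3,4-dihydro-2H-chromen-8-yl]-2,3-dihydro-4H-chromen-4-one
Conditions: H2 (1 atm), Pd/C (10%), EtOAc–MeOH, 25 °C
Reagents that add atoms: none
Why: Hydrogenolysis of the seven benzyl ethers under neutral conditions, which should leave both base-sensitive flavanone rings and all three stereocentres intact.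

**Compound list**

1 | 1-[2,4-bis(benzyloxy)-6-hydroxyphenyl]ethan-1-one | CC(=O)c1c(O)cc(OCc2ccccc2)cc1OCc1ccccc1 | starting material
2 | 1-[4,6-bis(benzyloxy)-2-hydroxy-3-iodophenyl]ethan-1-one | CC(=O)c1c(O)c(I)c(OCc2ccccc2)cc1OCc1ccccc1 | intermediate
3 | (E)-1-[4,6-bis(benzyloxy)-2-hydroxy-3-iodophenyl]-3-(dimethylamino)prop-2-en-1-one | CN(C)/C=C/C(=O)c1c(O)c(I)c(OCc2ccccc2)cc1OCc1ccccc1 | intermediate (not isolated)
4 | 5,7-bis(benzyloxy)-8-iodo-4H-chromen-4-one | O=c1ccoc2c(I)c(OCc3ccccc3)cc(OCc3ccccc3)c12 | intermediate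
5 | 3,4-bis(benzyloxy)benzaldehyde | O=Cc1ccc(OCc2ccccc2)c(OCc2ccccc2)c1 | starting material
6 | rac-1-[3,4-bis(benzyloxy)phenyl]prop-2-yn-1-ol | C#CC(O)c1ccc(OCc2ccccc2)c(OCc2ccccc2)c1 | intermediate
7 | rac-1-[3,4-bis(benzyloxy)phenyl]prop-2-yn-1-yl acetate | C#CC(OC(C)=O)c1ccc(OCc2ccccc2)c(OCc2ccccc2)c1 | intermediate
8 | 3,5-bis(benzyloxy)phenol | Oc1cc(OCc2ccccc2)cc(OCc2ccccc2)c1 | starting material
9 | 2-bromo-3,5-bis(benzyloxy)phenol | Oc1cc(OCc2ccccc2)cc(OCc2ccccc2)c1Br | intermediate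
10 | (1R)-1-[3,4-bis(benzyloxy)phenyl]prop-2-yn-1-yl 2-bromo-3,5-bis(benzyloxy)phenyl ether | C#C[C@@H](Oc1cc(OCc2ccccc2)cc(OCc2ccccc2)c1Br)c1ccc(OCc2ccccc2)c(OCc2ccccc2)c1 | intermediate
11 | 5,7-bis(benzyloxy)-8-{(3S)-3-[3,4-bis(benzyloxy)phenyl]-3-[2-bromo-3,5-bis(benzyloxy)phenoxy]prop-1-yn-1-yl}-4H-chromen-4-one | O=c1ccoc2c(C#C[C@@H](Oc3cc(OCc4ccccc4)cc(OCc4ccccc4)c3Br)c3ccc(OCc4ccccc4)c(OCc4ccccc4)c3)c(OCc3ccccc3)cc(OCc3ccccc3)c12 | intermediate
12 | 5,7-bis(benzyloxy)-8-{(Z)-[(2S)-2-[3,4-bis(benzyloxy)phenyl]-4,6-bis(benzyloxy)-1-benzofuran-3(2H)-ylidene]methyl}-4H-chromen-4-one | O=c1ccoc2c(/C=C3/c4c(OCc5ccccc5)cc(OCc5ccccc5)cc4O[C@H]3c3ccc(OCc4ccccc4)c(OCc4ccccc4)c3)c(OCc3ccccc3)cc(OCc3ccccc3)c12 | intermediate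
13 | 5,7-bis(benzyloxy)-8-{(S)-[(2S,3S)-2-[3,4-bis(benzyloxy)phenyl]-4,6-bis(benzyloxy)-3-hydroxy-2,3-dihydro-1-benzofuran-3-yl](hydroxy)methyl}-4H-chromen-4-one | O=c1ccoc2c([C@H](O)[C@@]3(O)c4c(OCc5ccccc5)cc(OCc5ccccc5)cc4O[C@H]3c3ccc(OCc4ccccc4)c(OCc4ccccc4)c3)c(OCc3ccccc3)cc(OCc3ccccc3)c12 | intermediate
14 | 5,7-bis(benzyloxy)-8-{[(2S,3R)-2-[3,4-bis(benzyloxy)phenyl]-4,6-bis(benzyloxy)-3-hydroxy-2,3-dihydro-1-benzofuran-3-yl]carbonyl}-4H-chromen-4-one | O=c1ccoc2c(C(=O)[C@@]3(O)c4c(OCc5ccccc5)cc(OCc5ccccc5)cc4O[C@H]3c3ccc(OCc4ccccc4)c(OCc4ccccc4)c3)c(OCc3ccccc3)cc(OCc3ccccc3)c12 | intermediate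
15 | potassium alkoxide of 14 (potassium (2S,3R)-3-aroyl-2-aryl-2,3-dihydro-1-benzofuran-3-olate) | O=c1ccoc2c(C(=O)[C@@]3([O-])c4c(OCc5ccccc5)cc(OCc5ccccc5)cc4O[C@H]3c3ccc(OCc4ccccc4)c(OCc4ccccc4)c3)c(OCc3ccccc3)cc(OCc3ccccc3)c12.[K+] | intermediate (not isolated)
16 | 5,7-bis(benzyloxy)-8-{(2S,3S)-2-[3,4-bis(benzyloxy)phenyl]-5,7-bis(benzyloxy)-3-hydroxy-4-oxo-3,4-dihydro-2H-chromen-3-yl}-4H-chromen-4-one | O=c1ccoc2c([C@@]3(O)C(=O)c4c(OCc5ccccc5)cc(OCc5ccccc5)cc4O[C@H]3c3ccc(OCc4ccccc4)c(OCc4ccccc4)c3)c(OCc3ccccc3)cc(OCc3ccccc3)c12 | intermediate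
17 | [4-(benzyloxy)phenyl]boronic acid | OB(O)c1ccc(OCc2ccccc2)cc1 | starting material
18 | (2R)-5,7-bis(benzyloxy)-2-[4-(benzyloxy)phenyl]-8-{(2S,3S)-2-[3,4-bis(benzyloxy)phenyl]-5,7-bis(benzyloxy)-3-hydroxy-4-oxo-3,4-dihydro-2H-chromen-3-yl}-2,3-dihydro-4H-chromen-4-one | O=C1C[C@H](c2ccc(OCc3ccccc3)cc2)Oc2c1c(OCc1ccccc1)cc(OCc1ccccc1)c2[C@@]1(O)C(=O)c2c(OCc3ccccc3)cc(OCc3ccccc3)cc2O[C@H]1c1ccc(OCc2ccccc2)c(OCc2ccccc2)c1 | intermediate
19 | samarium enolate of 20 (4-(diiodosamariooxy)-2H-chromene of unit A, C2 as in 20) | O=C1C[C@H](c2ccc(OCc3ccccc3)cc2)Oc2c1c(OCc1ccccc1)cc(OCc1ccccc1)c2C1=C(O[Sm](I)I)c2c(OCc3ccccc3)cc(OCc3ccccc3)cc2O[C@H]1c1ccc(OCc2ccccc2)c(OCc2ccccc2)c1 | intermediate (not isolated)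
20 | (2R,3S)-2-[3,4-bis(benzyloxy)phenyl]-5,7-bis(benzyloxy)-3-{(2R)-5,7-bis(benzyloxy)-2-[4-(benzyloxy)phenyl]-4-oxo-3,4-dihydro-2H-chromen-8-yl}-2,3-dihydro-4H-chromen-4-one | O=C1C[C@H](c2ccc(OCc3ccccc3)cc2)Oc2c1c(OCc1ccccc1)cc(OCc1ccccc1)c2[C@@H]1C(=O)c2c(OCc3ccccc3)cc(OCc3ccccc3)cc2O[C@H]1c1ccc(OCc2ccccc2)c(OCc2ccccc2)c1 | intermediate
21 | (2R,3S)-2-(3,4-dihydroxyphenyl)-5,7-dihydroxy-3-[(2R)-5,7-dihydroxy-2-(4-hydroxyphenyl)-4-oxo-3,4-dihydro-2H-chromen-8-yl]-2,3-dihydro-4H-chromen-4-one | O=C1C[C@H](c2ccc(O)cc2)Oc2c1c(O)cc(O)c2[C@@H]1C(=O)c2c(O)cc(O)cc2O[C@H]1c1ccc(O)c(O)c1 | target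

**Step count**

Total: 14 steps. Longest linear sequence: 11 steps (steps 3, 4 and 6 to 14, from 5 to 21).

**Steps most likely to fail**

Step 11. The alkoxide may shift the ring-A aryl carbon instead of C2, giving the chroman-3-one isomer whose C2–H is enolisable, so the C2 configuration would erode. The ketol equilibrium may also stop short of the six-membered ketone, or the alkoxide may attack the chromone. The fallback is an irreversible semipinacol shift one oxidation level lower, setting out from diol 13. Selective mesylation of the secondary benzylic hydroxyl (MsCl, Et3N, CH2Cl2, −40 °C) should give the secondary methanesulfonate of 13 F1. Treatment with Et3Al (CH2Cl2, −78 °C) should then push C2, held antiperiplanar to the sulfonate in the aluminium alkoxide, onto the benzylic carbon. After equilibration of C3 this gives 5,7-bis(benzyloxy)-8-{(2R,3S)-2-[3,4-bis(benzyloxy)phenyl]-5,7-bis(benzyloxy)-4-oxo-3,4-dihydro-2H-chromen-3-yl}-4H-chromen-4-one F2. Conjugate arylation of F2 with 17 under the conditions of step 12 rejoins the route at 20, replacing steps 11 to 13.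

Step 6. The electron-rich phenol ring may attack the copper allenylidene through carbon (C4 or C6) instead of oxygen, or the enantioselectivity may be poor. The fallback is reagent-controlled reduction followed by substitution with inversion, setting out from racemic alcohol 6. Oxidation with MnO2 (CH2Cl2, 25 °C) gives 1-[3,4-bis(benzyloxy)phenyl]prop-2-yn-1-one F3. CBS reduction (Me-CBS oxazaborolidine of the required hand, BH3·SMe2, THF, −30 °C) gives (1S)-1-[3,4-bis(benzyloxy)phenyl]prop-2-yn-1-ol F4. A Mitsunobu reaction of F4 with phenol 9 (PPh3, DIAD, toluene, −20 °C) alkylates only at oxygen and inverts the carbinol centre, rejoining the route at 10.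

Step 8. Palladium hydride may move the exocyclic double bond into the ring, which aromatises the product to a 3-benzylbenzofuran and destroys the C2 stereocentre. Hydrodebromination before cyclisation is also possible. The fallback is a tin hydride radical cyclisation without palladium hydride, setting out from 11. With Bu3SnH and AIBN (toluene, 80 °C) the aryl radical closes 5-exo-dig and should give the alkene as a mixture of 12 and the E isomer of 12 F5. OsO4/NMO converts F5 into the diol epimeric with 13 at the exocyclic carbinol carbon F6. IBX oxidation of F6, alone or mixed with 13, converges on ketol 14, where the route is rejoined.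

Further compounds
F1 | step 11 | secondary methanesulfonate of diol 13 | O=c1ccoc2c([C@H](OS(C)(=O)=O)[C@@]3(O)c4c(OCc5ccccc5)cc(OCc5ccccc5)cc4O[C@H]3c3ccc(OCc4ccccc4)c(OCc4ccccc4)c3)c(OCc3ccccc3)cc(OCc3ccccc3)c12
F2 | step 11 | 5,7-bis(benzyloxy)-8-{(2R,3S)-2-[3,4-bis(benzyloxy)phenyl]-5,7-bis(benzyloxy)-4-oxo-3,4-dihydro-2H-chromen-3-yl}-4H-chromen-4-one | O=c1ccoc2c([C@@H]3C(=O)c4c(OCc5ccccc5)cc(OCc5ccccc5)cc4O[C@H]3c3ccc(OCc4ccccc4)c(OCc4ccccc4)c3)c(OCc3ccccc3)cc(OCc3ccccc3)c12
F3 | step 6 | 1-[3,4-bis(benzyloxy)phenyl]prop-2-yn-1-one | C#CC(=O)c1ccc(OCc2ccccc2)c(OCc2ccccc2)c1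
F4 | step 6 | (1S)-1-[3,4-bis(benzyloxy)phenyl]prop-2-yn-1-ol | C#C[C@H](O)c1ccc(OCc2ccccc2)c(OCc2ccccc2)c1
F5 | step 8 | E isomer of 12 | O=c1ccoc2c(/C=C3\c4c(OCc5ccccc5)cc(OCc5ccccc5)cc4O[C@H]3c3ccc(OCc4ccccc4)c(OCc4ccccc4)c3)c(OCc3ccccc3)cc(OCc3ccccc3)c12
F6 | step 8 | epimer of diol 13 at the exocyclic carbinol carbon (R carbinol) | O=c1ccoc2c([C@@H](O)[C@@]3(O)c4c(OCc5ccccc5)cc(OCc5ccccc5)cc4O[C@H]3c3ccc(OCc4ccccc4)c(OCc4ccccc4)c3)c(OCc3ccccc3)cc(OCc3ccccc3)c12
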